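**Retrosynthetic overview**
- The route rests on ring A, the benzene ring C4a–C5–C6–C7–C8–C8a. It carries oxygen at C5, C7 and C8a, the 4-hydroxybenzyl group at C8 and the C4 acyl carbon at C4a, and its C4a–C8a edge is the enone C=C of a 2,3-dihydro-4H-pyran-4-one (ring C).
- Target 26 ⇐ 25 ⇐ 24 by removal of the C3 silyl ether and the two aryl MOM ethers.
- 24 ⇐ 11 + 20: ring A is grown on the chiral ring C by [4+2] cycloaddition (bonds C8–C8a and C4a–C5), then loss of PhSOH and MeOSiMe3.
- 11 ⇐ 5 ⇐ 2 + 3: ring C by asymmetric hetero-Diels–Alder reaction (sets C2), then trans C3 hydroxylation, silylation, C5 sulfenylation and S-oxidation; 20 ⇐ 17 ⇐ 14 ⇐ 12.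
- Ring order: ring C first, ring A second; ring B and the benzyl arene are bought with 1 and 12.

Key step: step 11

Assumption: the (R,R)-diol catalyst of step 2 is taken to give the 2S pyranone; if the first run shows the opposite sense, the (S,S)-diol is used and nothing else changes.

**Fragment 1: sulfinyl dihydropyranone 11**

Step 1
Reactants: 1 4-hydroxybenzaldehyde
Product: 2 4-(methoxymethoxy)benzaldehyde
Conditions: MOMCl, iPr2NEt, CH2Cl2, 0 °C → rt
Reagents that add atoms: chloromethyl methyl ether, COCCl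
Why: O-alkylation of the phenoxide by the α-chloro ether (Williamson-type MOM protection) is fast and leaves the aldehyde untouched.

Step 2
Reactants: 2 4-(methoxymethoxy)benzaldehyde; 3 (E)-1-(dimethylamino)-3-(tert-butyldimethylsilyloxy)buta-1,3-diene
Product: 5 (S)-2-[4-(methoxymethoxy)phenyl]-2,3-dihydro-4H-pyran-4-one, via aminal cycloadduct 4 (not isolated)
Conditions: (R,R)-1-naphthyl-TADDOL (20 mol %), toluene, −40 °C; then AcCl, CH2Cl2, −78 °C
Reagents that add atoms: none
Why: Hydrogen-bond-catalysed asymmetric hetero-Diels–Alder reaction: the TADDOL hydroxyl activates the aldehyde by a single hydrogen bond and one naphthyl group blocks a carbonyl face, so the aminosiloxy diene adds to the open face and sets C2 (S), and AcCl then removes the amino and silyl groups to unmask the enone.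

Step 3
Reactants: 5 (S)-2-[4-(methoxymethoxy)phenyl]-2,3-dihydro-4H-pyran-4-one
Product: 7 (2R,3R)-3-hydroxy-2-[4-(methoxymethoxy)phenyl]-2,3-dihydro-4H-pyran-4-one, via sodium enolate 6 (not isolated)
Conditions: NaN(SiMe3)2, THF, −78 °C; 2-(phenylsulfonyl)-3-phenyloxaziridine, −78 °C; AcOH
Reagents that add atoms: 2-(phenylsulfonyl)-3-phenyloxaziridine, O=S(=O)(c1ccccc1)N1OC1c1ccccc1
Why: Kinetic α'-deprotonation gives the cross-conjugated sodium enolate and the N-sulfonyloxaziridine transfers oxygen to C3 (Davis enolate hydroxylation) on the face of the nearly flat ring opposite the C2 aryl group, which sets C3 as R in a trans relation to C2 (C2 is unchanged in space; its descriptor turns from S to R only because oxygenated C3 now outranks the aryl group).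

Step 4
Reactants: 7 (2R,3R)-3-hydroxy-2-[4-(methoxymethoxy)phenyl]-2,3-dihydro-4H-pyran-4-one
Product: 8 (2R,3R)-3-(tert-butyldimethylsilyloxy)-2-[4-(methoxymethoxy)phenyl]-2,3-dihydro-4H-pyran-4-one
Conditions: TBSCl, imidazole, DMF, rt
Reagents that add atoms: tert-butyldimethylsilyl chloride, CC(C)(C)[Si](C)(C)Cl
Why: Silylation of the secondary α-hydroxy ketone under mild imidazole catalysis (Corey silylation) protects C3–OH without touching C3–H, the enone or the aryl MOM ether.

Step 5
Reactants: 8 (2R,3R)-3-(tert-butyldimethylsilyloxy)-2-[4-(methoxymethoxy)phenyl]-2,3-dihydro-4H-pyran-4-one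
Product: 10 (2R,3R)-3-(tert-butyldimethylsilyloxy)-2-[4-(methoxymethoxy)phenyl]-5-(phenylsulfanyl)-2,3-dihydro-4H-pyran-4-one, via chloro sulfide 9 (not isolated)
Conditions: PhSSPh, SO2Cl2, CH2Cl2, 0 °C (gives PhSCl); add to 8, CH2Cl2, −78 → 0 °C; then Et3N, 0 °C → rt
Reagents that add atoms: diphenyl disulfide, c1ccc(SSc2ccccc2)cc1 (delivers PhS as benzenesulfenyl chloride, ClSc1ccccc1)
Why: C5 is the nucleophilic enol-ether carbon of the vinylogous ester, so the sulfenyl chloride adds across C5=C6 with sulfur at C5 and chloride at C6, and Et3N then removes HCl through the acidic C5 hydrogen (sulfenyl chloride addition–dehydrochlorination, the standard α-sulfenylation of enones and enol ethers).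

Step 6
Reactants: 10 (2R,3R)-3-(tert-butyldimethylsilyloxy)-2-[4-(methoxymethoxy)phenyl]-5-(phenylsulfanyl)-2,3-dihydro-4H-pyran-4-one
Product: 11 (2R,3R)-3-(tert-butyldimethylsilyloxy)-2-[4-(methoxymethoxy)phenyl]-5-(phenylsulfinyl)-2,3-dihydro-4H-pyran-4-one
Conditions: mCPBA (1.0 equiv), CH2Cl2, −78 → −40 °C
Reagents that add atoms: 3-chloroperoxybenzoic acid, OOC(=O)c1cccc(Cl)c1
Why: One equivalent of peracid oxidises the electron-rich sulfide sulfur far faster than the electron-poor C5=C6 bond or the arenes (sulfide to sulfoxide oxidation), and the new sulfur stereocentre is irrelevant because it is lost in step 11.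

**Fragment 2: diene 20**

Step 7
Reactants: 12 3-(4-hydroxyphenyl)propanoic acid
Product: 14 3-[4-(methoxymethoxy)phenyl]propanoic acid, via MOM ester 13 (not isolated)
Conditions: MOMCl (2.4 equiv), iPr2NEt, CH2Cl2, 0 °C → rt; then LiOH, THF/H2O, rt; 1 M HCl to pH 4, 0 °C
Reagents that add atoms: chloromethyl methyl ether, COCCl; lithium hydroxide (hydroxide oxygen of the acid), [Li+].[OH-]
Why: MOMCl alkylates both the phenoxide and the carboxylate, and hydroxide then cleaves only the acyl–oxygen bond of the MOM ester (saponification), leaving the aryl acetal.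

Step 8
Reactants: 14 3-[4-(methoxymethoxy)phenyl]propanoic acid
Product: 17 methyl 5-[4-(methoxymethoxy)phenyl]-3-oxopentanoate, via acyl imidazolide 15 (not isolated), via acylmalonic half ester 16 (not isolated)
Conditions: CDI, THF, rt; then KO2CCH2CO2Me, MgCl2, Et3N, THF, rt → 45 °C; 1 M HCl, 0 °C
Reagents that add atoms: potassium monomethyl malonate, COC(=O)CC(=O)[O-].[K+]
Why: The acyl imidazolide acylates the magnesium enolate of the malonate half ester at carbon and the resulting acylmalonic half acid loses CO2 on acidification (Masamune–Brooks β-keto ester synthesis).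

Step 9
Reactants: 17 methyl 5-[4-(methoxymethoxy)phenyl]-3-oxopentanoate
Product: 18 methyl (Z)-5-[4-(methoxymethoxy)phenyl]-3-(trimethylsilyloxy)pent-2-enoate
Conditions: TMSCl, Et3N, toluene, rt
Reagents that add atoms: chlorotrimethylsilane, C[Si](C)(C)Cl
Why: The chelated enol of the β-keto ester is O-silylated by TMSCl/Et3N to the Z enol ether, which blocks the acidic C2 position for the next deprotonation.

Step 10
Reactants: 18 methyl (Z)-5-[4-(methoxymethoxy)phenyl]-3-(trimethylsilyloxy)pent-2-enoate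
Product: 20 1-methoxy-5-[4-(methoxymethoxy)phenyl]-1,3-bis(trimethylsilyloxy)penta-1,3-diene, via lithium dienolate 19 (not isolated)
Conditions: LiN(iPr)2, THF, −78 °C; TMSCl, −78 → 0 °C; used crude
Reagents that add atoms: chlorotrimethylsilane, C[Si](C)(C)Cl
Why: LiN(iPr)2 removes the γ-hydrogen at C4 to give the extended ester dienolate, which is silylated on oxygen to the ketene acetal (standard preparation of 1-alkoxy-1,3-bis(silyloxy)dienes); the C3=C4 geometry is of no consequence.

**Union and end game**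

Step 11
Reactants: 11 (2R,3R)-3-(tert-butyldimethylsilyloxy)-2-[4-(methoxymethoxy)phenyl]-5-(phenylsulfinyl)-2,3-dihydro-4H-pyran-4-one; 20 1-methoxy-5-[4-(methoxymethoxy)phenyl]-1,3-bis(trimethylsilyloxy)penta-1,3-diene
Product: 24 (2R,3R)-3-(tert-butyldimethylsilyloxy)-5,7-dihydroxy-8-[4-(methoxymethoxy)benzyl]-2-[4-(methoxymethoxy)phenyl]chroman-4-one, via cycloadduct 21 (not isolated), via dihydroarene 22 (not isolated), via 7-O-trimethylsilyl ether 23 (not isolated)
Conditions: 20 (2.5 equiv), toluene, −20 °C → rt, then 70 °C; then MeOH, PPTS (cat.), rt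
Reagents that add atoms: none
Why: The electron-rich diene 20 and the doubly activated C5=C6 bond of 11 combine in a normal-demand [4+2] cycloaddition (concerted but asynchronous, or Mukaiyama–Michael addition followed by collapse of the zwitterion), the benzyl-bearing terminus bonding to the β-carbon (future C8a) and the ketene-acetal carbon to the sulfinyl-bearing carbon (future C4a), as in the known benzannulations of 1-alkoxy-1,3-bis(silyloxy)dienes with sulfinyl- and halo-activated enones and quinones. Ring A closes as a six-membered carbocycle by this cycloaddition, cis-fused to ring C, so the C8a hydrogen and the C4a sulfinyl group are syn and thermal sulfoxide syn-elimination installs the C4a=C8a bond; collapse of the C5 silyl methyl ketal (loss of MeOSiMe3) and enolisation through the C8 hydrogen then aromatise the ring, and methanolysis frees the C7 phenol. The stereocentres formed at C4a, C5, C8 and C8a and the sulfur centre are all destroyed, so no new stereocentre has to be controlled, and C2 and C3 are not touched under these neutral conditions. The selectivity needed is regiochemical and is secured by the matched polarity of the partners: C6 of the vinylogous ester is the only electrophilic alkene carbon and C4 of the diene is its most nucleophilic one. Because the sulfinyl group sits on the quaternary C4a and the C7 oxygen stays silylated until after heating, no enolate that could expel the ring oxygen can form, so aromatisation proceeds by sulfenic acid loss and ring C stays closed.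

Step 12
Reactants: 24 (2R,3R)-3-(tert-butyldimethylsilyloxy)-5,7-dihydroxy-8-[4-(methoxymethoxy)benzyl]-2-[4-(methoxymethoxy)phenyl]chroman-4-one
Product: 25 (2R,3R)-3,5,7-trihydroxy-8-[4-(methoxymethoxy)benzyl]-2-[4-(methoxymethoxy)phenyl]chroman-4-one
Conditions: HF·pyridine, pyridine, THF, 0 °C → rt
Reagents that add atoms: none
Why: Acidic fluoride cleaves the secondary Si–O bond (fluoride desilylation) without generating phenoxides, so the base-labile C2–O1 bond and the C3 centre are not endangered, and the aryl MOM ethers are stable.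

Step 13
Reactants: 25 (2R,3R)-3,5,7-trihydroxy-8-[4-(methoxymethoxy)benzyl]-2-[4-(methoxymethoxy)phenyl]chroman-4-one
Product: 26 (2R,3R)-3,5,7-trihydroxy-8-(4-hydroxybenzyl)-2-(4-hydroxyphenyl)chroman-4-one
Conditions: HCl (conc., cat.), MeOH, 45 °C
Reagents that add atoms: none
Why: Acid-catalysed acetal exchange with methanol removes both aryl MOM groups as dimethoxymethane under conditions that trans-dihydroflavonols tolerate, leaving C2 and C3 untouched.

**Compound list**
1 | 4-hydroxybenzaldehyde | O=Cc1ccc(O)cc1 | starting material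
2 | 4-(methoxymethoxy)benzaldehyde | COCOc1ccc(C=O)cc1 | intermediate
3 | (E)-1-(dimethylamino)-3-(tert-butyldimethylsilyloxy)buta-1,3-diene | CN(C)/C=C/C(=C)O[Si](C)(C)C(C)(C)C | starting material
4 | (6S)-4-(tert-butyldimethylsilyloxy)-N,N-dimethyl-6-[4-(methoxymethoxy)phenyl]-5,6-dihydro-2H-pyran-2-amine (aminal centre unassigned) | CN(C)C1C=C(O[Si](C)(C)C(C)(C)C)C[C@@H](c2ccc(OCOC)cc2)O1 | intermediate
5 | (S)-2-[4-(methoxymethoxy)phenyl]-2,3-dihydro-4H-pyran-4-one | O=C1C=CO[C@H](c2ccc(OCOC)cc2)C1 | intermediate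
6 | sodium (2S)-2-[4-(methoxymethoxy)phenyl]-2H-pyran-4-olate | [Na+].[O-]C1=C[C@@H](c2ccc(OCOC)cc2)OC=C1 | intermediate
7 | (2R,3R)-3-hydroxy-2-[4-(methoxymethoxy)phenyl]-2,3-dihydro-4H-pyran-4-one | O=C1C=CO[C@H](c2ccc(OCOC)cc2)[C@H]1O | intermediate
8 | (2R,3R)-3-(tert-butyldimethylsilyloxy)-2-[4-(methoxymethoxy)phenyl]-2,3-dihydro-4H-pyran-4-one | O=C1C=CO[C@H](c2ccc(OCOC)cc2)[C@H]1O[Si](C)(C)C(C)(C)C | intermediate
9 | (2R,3R)-3-(tert-butyldimethylsilyloxy)-6-chloro-2-[4-(methoxymethoxy)phenyl]-5-(phenylsulfanyl)tetrahydro-4H-pyran-4-one (C5 and C6 unassigned) | O=C1C(Sc2ccccc2)C(Cl)O[C@H](c2ccc(OCOC)cc2)[C@H]1O[Si](C)(C)C(C)(C)C | intermediate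
10 | (2R,3R)-3-(tert-butyldimethylsilyloxy)-2-[4-(methoxymethoxy)phenyl]-5-(phenylsulfanyl)-2,3-dihydro-4H-pyran-4-one | O=C1C(Sc2ccccc2)=CO[C@H](c2ccc(OCOC)cc2)[C@H]1O[Si](C)(C)C(C)(C)C | intermediate
11 | (2R,3R)-3-(tert-butyldimethylsilyloxy)-2-[4-(methoxymethoxy)phenyl]-5-(phenylsulfinyl)-2,3-dihydro-4H-pyran-4-one (both epimers at sulfur) | O=C1C(S(=O)c2ccccc2)=CO[C@H](c2ccc(OCOC)cc2)[C@H]1O[Si](C)(C)C(C)(C)C | intermediate
12 | 3-(4-hydroxyphenyl)propanoic acid | OC(=O)CCc1ccc(O)cc1 | starting material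
13 | methoxymethyl 3-[4-(methoxymethoxy)phenyl]propanoate | COCOC(=O)CCc1ccc(OCOC)cc1 | intermediate
14 | 3-[4-(methoxymethoxy)phenyl]propanoic acid | OC(=O)CCc1ccc(OCOC)cc1 | intermediate
15 | 1-{3-[4-(methoxymethoxy)phenyl]propanoyl}-1H-imidazole | O=C(CCc1ccc(OCOC)cc1)n1ccnc1 | intermediate
16 | 3-methoxy-2-{3-[4-(methoxymethoxy)phenyl]propanoyl}-3-oxopropanoic acid (formed as its magnesium chelate) | COC(=O)C(C(=O)O)C(=O)CCc1ccc(OCOC)cc1 | intermediate
17 | methyl 5-[4-(methoxymethoxy)phenyl]-3-oxopentanoate | COC(=O)CC(=O)CCc1ccc(OCOC)cc1 | intermediate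
18 | methyl (Z)-5-[4-(methoxymethoxy)phenyl]-3-(trimethylsilyloxy)pent-2-enoate | COC(=O)/C=C(\O[Si](C)(C)C)CCc1ccc(OCOC)cc1 | intermediate
19 | lithium 1-methoxy-5-[4-(methoxymethoxy)phenyl]-3-(trimethylsilyloxy)penta-1,3-dien-1-olate | [Li+].[O-]C(OC)=CC(O[Si](C)(C)C)=CCc1ccc(OCOC)cc1 | intermediate
20 | 1-methoxy-5-[4-(methoxymethoxy)phenyl]-1,3-bis(trimethylsilyloxy)penta-1,3-diene (geometry unassigned) | COC(O[Si](C)(C)C)=CC(O[Si](C)(C)C)=CCc1ccc(OCOC)cc1 | intermediate
21 | (2R,3R)-3-(tert-butyldimethylsilyloxy)-5-methoxy-8-[4-(methoxymethoxy)benzyl]-2-[4-(methoxymethoxy)phenyl]-4a-(phenylsulfinyl)-5,7-bis(trimethylsilyloxy)-2,3,4a,5,8,8a-hexahydro-4H-chromen-4-one (cis ring fusion; C4a, C5, C8, C8a and S unassigned) | O=C1C2(S(=O)c3ccccc3)C(OC)(O[Si](C)(C)C)C=C(O[Si](C)(C)C)C(Cc3ccc(OCOC)cc3)C2O[C@H](c2ccc(OCOC)cc2)[C@H]1O[Si](C)(C)C(C)(C)C | intermediate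
22 | (2R,3R)-3-(tert-butyldimethylsilyloxy)-5-methoxy-8-[4-(methoxymethoxy)benzyl]-2-[4-(methoxymethoxy)phenyl]-5,7-bis(trimethylsilyloxy)-2,3,5,8-tetrahydro-4H-chromen-4-one (C5 and C8 unassigned) | O=C1C2=C(O[C@H](c3ccc(OCOC)cc3)[C@H]1O[Si](C)(C)C(C)(C)C)C(Cc1ccc(OCOC)cc1)C(O[Si](C)(C)C)=CC2(OC)O[Si](C)(C)C | intermediate
23 | (2R,3R)-3-(tert-butyldimethylsilyloxy)-5-hydroxy-8-[4-(methoxymethoxy)benzyl]-2-[4-(methoxymethoxy)phenyl]-7-(trimethylsilyloxy)chroman-4-one | O=C1c2c(O)cc(O[Si](C)(C)C)c(Cc3ccc(OCOC)cc3)c2O[C@H](c2ccc(OCOC)cc2)[C@H]1O[Si](C)(C)C(C)(C)C | intermediate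
24 | (2R,3R)-3-(tert-butyldimethylsilyloxy)-5,7-dihydroxy-8-[4-(methoxymethoxy)benzyl]-2-[4-(methoxymethoxy)phenyl]chroman-4-one | O=C1c2c(O)cc(O)c(Cc3ccc(OCOC)cc3)c2O[C@H](c2ccc(OCOC)cc2)[C@H]1O[Si](C)(C)C(C)(C)C | intermediate
25 | (2R,3R)-3,5,7-trihydroxy-8-[4-(methoxymethoxy)benzyl]-2-[4-(methoxymethoxy)phenyl]chroman-4-one | O=C1c2c(O)cc(O)c(Cc3ccc(OCOC)cc3)c2O[C@H](c2ccc(OCOC)cc2)[C@H]1O | intermediate
26 | (2R,3R)-3,5,7-trihydroxy-8-(4-hydroxybenzyl)-2-(4-hydroxyphenyl)chroman-4-one | O=C1c2c(O)cc(O)c(Cc3ccc(O)cc3)c2O[C@H](c2ccc(O)cc2)[C@H]1O | target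

**Step count**
Total steps: 13. Longest linear sequence: 9 (steps 1–6, then 11–13); the diene branch is steps 7–10.

**Steps most likely to fail**

Step 11. The C5=C6 bond of 11 is a push–pull alkene and may react too slowly as a dienophile, so that the diene is consumed by silyl transfer or by the sulfenic acid before it cycloadds. A second hazard is hydrolysis of the C7 silyl enol ether before sulfoxide loss, which would permit β-elimination of the ring oxygen and opening of ring C. The fallback replaces the cycloaddition by an anionic Michael–Claisen annulation and sets out from 11 and from β-keto ester 17. Compound 17 is converted with NaH and then nBuLi (THF, 0 °C) into the sodium lithium dianion of methyl 5-[4-(methoxymethoxy)phenyl]-3-oxopentanoate F1. F1 should add through its γ-carbon to C6 of 11 at −78 °C and give, after a buffered quench, the Michael adduct methyl 4-[(5R,6R)-5-(tert-butyldimethylsilyloxy)-6-[4-(methoxymethoxy)phenyl]-4-oxo-3-(phenylsulfinyl)tetrahydro-2H-pyran-2-yl]-5-[4-(methoxymethoxy)phenyl]-3-oxopentanoate F2. NaOMe in MeOH should then close ring A by Claisen condensation of the sulfinyl-stabilised carbanion on the ester, as in the dimedone synthesis, to give (2R,3R)-3-(tert-butyldimethylsilyloxy)-8-[4-(methoxymethoxy)benzyl]-2-[4-(methoxymethoxy)phenyl]-4a-(phenylsulfinyl)-2,3,8,8a-tetrahydro-4H-chromene-4,5,7(4aH,6H)-trione F3. Warming F3 in toluene should expel benzenesulfenic acid and, after enolisation, the route is rejoined at 24.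

Step 5. The sulfenyl chloride may add sluggishly to the deactivated enol ether, may sulfenylate the electron-rich arenes, or the dehydrochlorination may stall at the chloro sulfide. The fallback replaces electrophilic sulfenylation by halogenation and cross-coupling and sets out from 8. I2 and pyridine in CH2Cl2 should give (2R,3R)-3-(tert-butyldimethylsilyloxy)-5-iodo-2-[4-(methoxymethoxy)phenyl]-2,3-dihydro-4H-pyran-4-one F4. C–S coupling of F4 with thiophenol under zerovalent palladium catalysis (Pd2(dba)3, Xantphos, iPr2NEt, dioxane, 90 °C) should then give sulfide 10, where the route is rejoined.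

Step 3. The sodium enolate may open ring C by β-elimination of the ring oxygen, which on re-closure would erode the C2 configuration, or it may be captured by the sulfonimine by-product. The fallback avoids a free enolate and sets out from 5. Mn(OAc)3·2H2O in refluxing benzene should acetoxylate the α'-position through an enolate of trivalent manganese, anti to the aryl group, and give (2R,3R)-2-[4-(methoxymethoxy)phenyl]-4-oxo-3,4-dihydro-2H-pyran-3-yl acetate F5. Methanolysis of F5 (K2CO3 cat., MeOH, 0 °C) should give alcohol 7, where the route is rejoined.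

**Further compounds**
F1 | step 11 | sodium lithium dianion of methyl 5-[4-(methoxymethoxy)phenyl]-3-oxopentanoate | [Na+].[Li+].COC([O-])=CC([O-])=CCc1ccc(OCOC)cc1
F2 | step 11 | methyl 4-[(5R,6R)-5-(tert-butyldimethylsilyloxy)-6-[4-(methoxymethoxy)phenyl]-4-oxo-3-(phenylsulfinyl)tetrahydro-2H-pyran-2-yl]-5-[4-(methoxymethoxy)phenyl]-3-oxopentanoate | COC(=O)CC(=O)C(Cc1ccc(OCOC)cc1)C1O[C@H](c2ccc(OCOC)cc2)[C@@H](O[Si](C)(C)C(C)(C)C)C(=O)C1S(=O)c1ccccc1
F3 | step 11 | (2R,3R)-3-(tert-butyldimethylsilyloxy)-8-[4-(methoxymethoxy)benzyl]-2-[4-(methoxymethoxy)phenyl]-4a-(phenylsulfinyl)-2,3,8,8a-tetrahydro-4H-chromene-4,5,7(4aH,6H)-trione | O=C1C2(S(=O)c3ccccc3)C(=O)CC(=O)C(Cc3ccc(OCOC)cc3)C2O[C@H](c2ccc(OCOC)cc2)[C@H]1O[Si](C)(C)C(C)(C)C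
F4 | step 5 | (2R,3R)-3-(tert-butyldimethylsilyloxy)-5-iodo-2-[4-(methoxymethoxy)phenyl]-2,3-dihydro-4H-pyran-4-one | O=C1C(I)=CO[C@H](c2ccc(OCOC)cc2)[C@H]1O[Si](C)(C)C(C)(C)C
F5 | step 3 | (2R,3R)-2-[4-(methoxymethoxy)phenyl]-4-oxo-3,4-dihydro-2H-pyran-3-yl acetate | O=C1C=CO[C@H](c2ccc(OCOC)cc2)[C@H]1OC(C)=O
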